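**Retrosynthetic overview**
- Feature: the dihydropyran ring is fused to the arene at the adjacent carbons C4a (bonded to C4) and C8a (bonded to O1), and C8, the other neighbour of C8a, carries a methyl. An aryl iodide with iodine at C8a, methyl at C8 and one free ortho C–H at C4a therefore maps onto an ortho-alkylation/ipso-etherification.
- Side chain: the C13' acid comes from the allylic alcohol; C5'–C6' is made by alkylating the C10 sulfone 13 (from geranyl bromide) with allylic bromide 9, then desulfonylation; C5' is oxygenated by SeO2 on the prenyl terminus of chroman 7.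
- Chroman 7: palladium/norbornene annulation of aryl iodide 2 with bromohydrin 6 forms C4–C4a and O1–C8a; C2 comes unchanged from (R)-linalool.
- Ring order: the benzene ring is bought; the dihydropyran ring is the only ring formed (step 4).

Key step: step 4

Assumption: commercial (R)-(−)-linalool is taken as enantiomerically pure; C2 is never touched, so its enantiomeric purity passes unchanged into the target. Chroman locants C2–C8a and side-chain locants C1'–C13' are used throughout.

**Route**

Step 1
Reactants: 1 4-iodo-3-methylphenol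
Product: 2 1-iodo-4-(methoxymethoxy)-2-methylbenzene
Conditions: MOMCl, i-Pr2NEt, CH2Cl2, 0 °C → rt
Reagents that add atoms: chloromethyl methyl ether, COCCl
Why: O-alkylation of the phenol by the reactive α-chloro ether (Williamson-type acetal formation) gives a MOM ether that tolerates the carbonate, organolithium and hydride conditions ahead.

Step 2
Reactants: 3 (R)-linalool
Product: 5 (R)-3,7-dimethyloct-6-ene-1,3-diol, via alkylborane 4 (not isolated)
Conditions: 9-BBN (1.5 equiv), THF, 0 °C → rt; then NaOH, H2O2, H2O, 0 °C → rt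
Reagents that add atoms: hydrogen peroxide, OO
Why: Brown hydroboration–oxidation with 9-BBN places boron on the terminal carbon of the vinyl group much faster than on the trisubstituted 6,7-alkene, and no bond to the carbinol stereocenter is broken.

Step 3
Reactants: 5 (R)-3,7-dimethyloct-6-ene-1,3-diol
Product: 6 (R)-1-bromo-3,7-dimethyloct-6-en-3-ol
Conditions: CBr4, PPh3, 2,6-lutidine, CH2Cl2, −20 → 0 °C
Reagents that add atoms: carbon tetrabromide, BrC(Br)(Br)Br
Why: Appel reaction in which only the primary hydroxyl forms an alkoxyphosphonium ion open to SN2 displacement by bromide, while the lutidine buffer keeps HBr away from the alkene and the tertiary alcohol.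

Step 4
Reactants: 2 1-iodo-4-(methoxymethoxy)-2-methylbenzene; 6 (R)-1-bromo-3,7-dimethyloct-6-en-3-ol
Product: 7 (R)-6-(methoxymethoxy)-2,8-dimethyl-2-(4-methylpent-3-en-1-yl)chroman
Conditions: Pd(OAc)2 (10 mol %), XPhos (20 mol %), norbornene (1.5 equiv), Cs2CO3 (3 equiv), 6 (1.5 equiv), 1,4-dioxane, 100 °C
Reagents that add atoms: none
Why: Proposed new method: zerovalent palladium should add to the C–I bond of 2, norbornene then inserts and the single free ortho C–H (future C4a) is palladated to an aryl–norbornyl palladacycle, which takes up the primary bromide of 6 (via tetravalent palladium) and forms C4–C4a by reductive elimination. With both ortho positions now filled, norbornene is expelled by β-carbon elimination, the tertiary hydroxyl binds the arylpalladium halide and is deprotonated by Cs2CO3, and C–O reductive elimination at the ipso carbon closes the dihydropyran ring as a six-membered aryl ether (O1–C8a) from a seven-membered palladacycle. The closest known reaction types are the palladium/norbornene annulation of aryl iodides with epoxides to 2,3-dihydrobenzofurans and the palladium-catalysed cyclization of tertiary alcohols onto aryl halides under bulky biarylphosphine ligands. No stereocenter is created: C2 comes from (R)-linalool and none of its bonds is broken, so its configuration is carried through. The step needs mono-alkylation at C4a and alkylation before etherification: the C8 methyl blocks the other ortho site and supplies the ortho effect that drives norbornene extrusion, the aryl iodide adds to zerovalent palladium much faster than the alkyl bromide, and direct etherification of the aryl iodide is slower than the norbornene relay. The tertiary alkoxide has no hydrogen for β-hydride elimination, and carbonate is too weak a base to close 6 to its oxetane at a competitive rate.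

Step 5
Reactants: 7 (R)-6-(methoxymethoxy)-2,8-dimethyl-2-(4-methylpent-3-en-1-yl)chroman
Product: 8 (E)-5-[(R)-6-(methoxymethoxy)-2,8-dimethylchroman-2-yl]-2-methylpent-2-en-1-ol
Conditions: SeO2 (0.3 equiv), t-BuOOH (3 equiv), salicylic acid (0.1 equiv), CH2Cl2, 0 °C → rt
Reagents that add atoms: selenium dioxide, O=[Se]=O; tert-butyl hydroperoxide, CC(C)(C)OO
Why: Riley allylic oxidation (ene reaction, then [2,3]-sigmatropic shift) of the only alkene attacks the methyl trans to the chain on the gem-dimethyl terminus, so the (E)-allylic alcohol should form, and substoichiometric SeO2 limits over-oxidation.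

Step 6
Reactants: 8 (E)-5-[(R)-6-(methoxymethoxy)-2,8-dimethylchroman-2-yl]-2-methylpent-2-en-1-ol
Product: 9 (R)-2-[(E)-5-bromo-4-methylpent-3-en-1-yl]-6-(methoxymethoxy)-2,8-dimethylchroman
Conditions: CBr4, PPh3, CH2Cl2, −20 → 0 °C
Reagents that add atoms: carbon tetrabromide, BrC(Br)(Br)Br
Why: Appel bromination of the primary allylic alcohol proceeds by SN2 on the alkoxyphosphonium ion at low temperature, without allylic transposition or loss of the E geometry; the bromide is used directly.

Step 7
Reactants: 10 geranyl bromide, (E)-1-bromo-3,7-dimethylocta-2,6-diene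
Product: 11 geranyl phenyl sulfone, (E)-[(3,7-dimethylocta-2,6-dien-1-yl)sulfonyl]benzene
Conditions: PhSO2Na, DMF, rt
Reagents that add atoms: sodium benzenesulfinate, [Na+].[O-]S(=O)c1ccccc1
Why: The sulfinate alkylates at sulfur by SN2 at the primary allylic bromide in a polar aprotic solvent, leaving the 2E alkene in place.

Step 8
Reactants: 11 geranyl phenyl sulfone
Product: 12 (2E,6E)-2,6-dimethyl-8-(phenylsulfonyl)octa-2,6-dien-1-ol
Conditions: SeO2 (0.3 equiv), t-BuOOH (3 equiv), salicylic acid (0.1 equiv), CH2Cl2, rt
Reagents that add atoms: selenium dioxide, O=[Se]=O; tert-butyl hydroperoxide, CC(C)(C)OO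
Why: Riley allylic oxidation picks the electron-rich terminal alkene over the alkene deactivated by the neighbouring sulfonyl group and oxidises its E-methyl, giving the (2E)-allylic alcohol.

Step 9
Reactants: 12 (2E,6E)-2,6-dimethyl-8-(phenylsulfonyl)octa-2,6-dien-1-ol
Product: 13 tert-butyl{[(2E,6E)-2,6-dimethyl-8-(phenylsulfonyl)octa-2,6-dien-1-yl]oxy}dimethylsilane
Conditions: TBSCl, imidazole, DMF, rt
Reagents that add atoms: tert-butyldimethylsilyl chloride, CC(C)(C)[Si](C)(C)Cl
Why: Imidazole-mediated silylation of the primary alcohol gives an ether stable to n-BuLi and LiBHEt3 and removable by fluoride without touching the aryl MOM ether.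

Step 10
Reactants: 13 tert-butyl{[(2E,6E)-2,6-dimethyl-8-(phenylsulfonyl)octa-2,6-dien-1-yl]oxy}dimethylsilane; 9 (R)-2-[(E)-5-bromo-4-methylpent-3-en-1-yl]-6-(methoxymethoxy)-2,8-dimethylchroman
Product: 15 tert-butyl{[(2E,6E,10E)-13-[(R)-6-(methoxymethoxy)-2,8-dimethylchroman-2-yl]-2,6,10-trimethyl-8-(phenylsulfonyl)trideca-2,6,10-trien-1-yl]oxy}dimethylsilane (both epimers at the sulfonyl-bearing carbon), via lithiated sulfone 14 (not isolated)
Conditions: n-BuLi, THF, −78 °C; then 9, −78 → −20 °C
Reagents that add atoms: none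
Why: The α-sulfonyl allylic carbanion is alkylated at its α carbon by the primary allylic bromide (SN2, sulfone-based prenyl chain coupling), forming C5'–C6' with all alkenes in place; the new sulfonyl-bearing stereocenter forms without control and is removed in step 11.

Step 11
Reactants: 15 coupled sulfone
Product: 16 tert-butyl{[(2E,6E,10E)-13-[(R)-6-(methoxymethoxy)-2,8-dimethylchroman-2-yl]-2,6,10-trimethyltrideca-2,6,10-trien-1-yl]oxy}dimethylsilane
Conditions: PdCl2(dppp) (5 mol %), LiBHEt3 (2.5 equiv), THF, 0 °C → rt
Reagents that add atoms: none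
Why: Palladium-catalysed reductive desulfonylation: zerovalent palladium formed in situ ionises the allylic C–S bond and hydride is delivered to the less substituted terminus of the dppp-ligated π-allyl complex, which should keep the C7'=C8' alkene in place with E geometry.

Step 12
Reactants: 16 silyl ether
Product: 17 (2E,6E,10E)-13-[(R)-6-(methoxymethoxy)-2,8-dimethylchroman-2-yl]-2,6,10-trimethyltrideca-2,6,10-trien-1-ol
Conditions: Bu4NF, THF, 0 °C → rt
Reagents that add atoms: none
Why: Fluoride-driven cleavage of the Si–O bond frees the primary allylic alcohol while the MOM acetal is inert to fluoride.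

Step 13
Reactants: 17 allylic alcohol
Product: 18 (2E,6E,10E)-13-[(R)-6-(methoxymethoxy)-2,8-dimethylchroman-2-yl]-2,6,10-trimethyltrideca-2,6,10-trienal
Conditions: MnO2, CH2Cl2, rt
Reagents that add atoms: none
Why: MnO2 oxidises allylic alcohols selectively to enals without isomerising the E alkene and without touching the isolated alkenes or the protected chromanol.

Step 14
Reactants: 18 enal
Product: 19 (2E,6E,10E)-13-[(R)-6-(methoxymethoxy)-2,8-dimethylchroman-2-yl]-2,6,10-trimethyltrideca-2,6,10-trienoic acid
Conditions: NaClO2, NaH2PO4, 2-methyl-2-butene, t-BuOH/H2O, rt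
Reagents that add atoms: sodium chlorite, [Na+].[O-]Cl=O
Why: Pinnick oxidation converts the enal to the acid through its chlorous acid adduct, with 2-methyl-2-butene trapping hypochlorous acid before it can attack the alkenes or the electron-rich arene.

Step 15
Reactants: 19 MOM-protected acid
Product: 20 garcinoic acid, (2E,6E,10E)-13-[(R)-6-hydroxy-2,8-dimethylchroman-2-yl]-2,6,10-trimethyltrideca-2,6,10-trienoic acid
Conditions: 2 M aq. HCl, THF, 40 °C
Reagents that add atoms: none
Why: Acid-catalysed hydrolysis of the aryl methoxymethyl acetal through its oxocarbenium ion should free the phenol under conditions mild enough for the trisubstituted alkenes and the enoic acid.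

**Compound list**
1 | 4-iodo-3-methylphenol | Cc1cc(O)ccc1I | starting material
2 | 1-iodo-4-(methoxymethoxy)-2-methylbenzene | COCOc1ccc(I)c(C)c1 | intermediate
3 | (R)-linalool, (R)-3,7-dimethylocta-1,6-dien-3-ol | CC(C)=CCC[C@@](C)(O)C=C | starting material
4 | (S)-1-(9-borabicyclo[3.3.1]nonan-9-yl)-3,7-dimethyloct-6-en-3-ol (alkylborane) | CC(C)=CCC[C@@](C)(O)CCB1C2CCCC1CCC2 | intermediate (not isolated)
5 | (R)-3,7-dimethyloct-6-ene-1,3-diol | CC(C)=CCC[C@@](C)(O)CCO | intermediate
6 | (R)-1-bromo-3,7-dimethyloct-6-en-3-ol | CC(C)=CCC[C@@](C)(O)CCBr | intermediate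
7 | (R)-6-(methoxymethoxy)-2,8-dimethyl-2-(4-methylpent-3-en-1-yl)chroman | CC(C)=CCC[C@]1(C)CCc2cc(OCOC)cc(C)c2O1 | intermediate
8 | (E)-5-[(R)-6-(methoxymethoxy)-2,8-dimethylchroman-2-yl]-2-methylpent-2-en-1-ol | OC/C(C)=C/CC[C@]1(C)CCc2cc(OCOC)cc(C)c2O1 | intermediate
9 | (R)-2-[(E)-5-bromo-4-methylpent-3-en-1-yl]-6-(methoxymethoxy)-2,8-dimethylchroman | BrC/C(C)=C/CC[C@]1(C)CCc2cc(OCOC)cc(C)c2O1 | intermediate
10 | geranyl bromide, (E)-1-bromo-3,7-dimethylocta-2,6-diene | CC(C)=CCC/C(C)=C/CBr | starting material
11 | geranyl phenyl sulfone | CC(C)=CCC/C(C)=C/CS(=O)(=O)c1ccccc1 | intermediate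
12 | (2E,6E)-2,6-dimethyl-8-(phenylsulfonyl)octa-2,6-dien-1-ol | OC/C(C)=C/CC/C(C)=C/CS(=O)(=O)c1ccccc1 | intermediate
13 | tert-butyl{[(2E,6E)-2,6-dimethyl-8-(phenylsulfonyl)octa-2,6-dien-1-yl]oxy}dimethylsilane | CC(C)(C)[Si](C)(C)OC/C(C)=C/CC/C(C)=C/CS(=O)(=O)c1ccccc1 | intermediate
14 | α-lithio derivative of sulfone 13 | CC(C)(C)[Si](C)(C)OC/C(C)=C/CC/C(C)=C/C([Li])S(=O)(=O)c1ccccc1 | intermediate (not isolated)
15 | tert-butyl{[(2E,6E,10E)-13-[(R)-6-(methoxymethoxy)-2,8-dimethylchroman-2-yl]-2,6,10-trimethyl-8-(phenylsulfonyl)trideca-2,6,10-trien-1-yl]oxy}dimethylsilane, epimer mixture at C8 of the chain | CC(C)(C)[Si](C)(C)OC/C(C)=C/CC/C(C)=C/C(C/C(C)=C/CC[C@]1(C)CCc2cc(OCOC)cc(C)c2O1)S(=O)(=O)c1ccccc1 | intermediate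
16 | tert-butyl{[(2E,6E,10E)-13-[(R)-6-(methoxymethoxy)-2,8-dimethylchroman-2-yl]-2,6,10-trimethyltrideca-2,6,10-trien-1-yl]oxy}dimethylsilane | CC(C)(C)[Si](C)(C)OC/C(C)=C/CC/C(C)=C/CC/C(C)=C/CC[C@]1(C)CCc2cc(OCOC)cc(C)c2O1 | intermediate
17 | (2E,6E,10E)-13-[(R)-6-(methoxymethoxy)-2,8-dimethylchroman-2-yl]-2,6,10-trimethyltrideca-2,6,10-trien-1-ol | OC/C(C)=C/CC/C(C)=C/CC/C(C)=C/CC[C@]1(C)CCc2cc(OCOC)cc(C)c2O1 | intermediate
18 | (2E,6E,10E)-13-[(R)-6-(methoxymethoxy)-2,8-dimethylchroman-2-yl]-2,6,10-trimethyltrideca-2,6,10-trienal | O=C/C(C)=C/CC/C(C)=C/CC/C(C)=C/CC[C@]1(C)CCc2cc(OCOC)cc(C)c2O1 | intermediate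
19 | (2E,6E,10E)-13-[(R)-6-(methoxymethoxy)-2,8-dimethylchroman-2-yl]-2,6,10-trimethyltrideca-2,6,10-trienoic acid | OC(=O)/C(C)=C/CC/C(C)=C/CC/C(C)=C/CC[C@]1(C)CCc2cc(OCOC)cc(C)c2O1 | intermediate
20 | garcinoic acid, (2E,6E,10E)-13-[(R)-6-hydroxy-2,8-dimethylchroman-2-yl]-2,6,10-trimethyltrideca-2,6,10-trienoic acid | OC(=O)/C(C)=C/CC/C(C)=C/CC/C(C)=C/CC[C@]1(C)CCc2cc(O)cc(C)c2O1 | target

**Totals**
Total step count: 15.
Longest linear sequence: 11 steps, from (R)-linalool 3 to 20 (steps 2, 3, 4, 5, 6, 10, 11, 12, 13, 14, 15).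

**Steps most likely to fail**

1. Step 4. The relay may stall: the palladacycle may take up the β-oxygenated bromide too slowly, so that 6 is lost to oxetane closure or HBr elimination. Alternatively, C–O reductive elimination from the hindered arylpalladium alkoxide may be slow enough that the aryl group is diverted to reduction or norbornene-containing by-products. The fallback uses known chemistry and forms the two bonds in separate steps; it sets out from (R)-linalool 3, through its borane 4, and comes back at 7. 3-Bromo-5-methylphenol is chlorinated with SO2Cl2 (CH2Cl2, 0 °C), which should go mainly para to the hydroxyl as with 3,5-dimethylphenol, to give 3-bromo-4-chloro-5-methylphenol F1. Protection (MOMCl, i-Pr2NEt) gives 1-bromo-2-chloro-5-(methoxymethoxy)-3-methylbenzene F2. Borane 4, made as in step 2 but not oxidised, undergoes B-alkyl Suzuki–Miyaura coupling with F2 at the C–Br bond (PdCl2(dppf), K3PO4, THF/H2O, 60 °C) to give (R)-1-[2-chloro-5-(methoxymethoxy)-3-methylphenyl]-3,7-dimethyloct-6-en-3-ol F3. Intramolecular Buchwald–Hartwig etherification of the tertiary alcohol onto the aryl chloride (Pd(OAc)2, 2-(di-tert-butylphosphino)-1,1'-binaphthyl, Cs2CO3, toluene, 100 °C) should then close the ring to 7.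

2. Step 5. The allylic oxidation may be slow or unselective: over-oxidation to the enal, attack at the C2' methylene, or oxidation of the electron-rich aryl ether. The fallback rebuilds the oxidised terminus by olefination; it sets out from 7 and comes back at 8. Lemieux–Johnson cleavage of the trisubstituted alkene (OsO4 cat., NaIO4, 2,6-lutidine, dioxane/H2O) gives 3-[(S)-6-(methoxymethoxy)-2,8-dimethylchroman-2-yl]propanal F4, in which the spatial arrangement at C2 is unchanged and only the descriptor changes with the priorities. Wittig reaction with ethyl 2-(triphenylphosphoranylidene)propanoate (CH2Cl2, rt) should give ethyl (E)-5-[(R)-6-(methoxymethoxy)-2,8-dimethylchroman-2-yl]-2-methylpent-2-enoate F5 with the E selectivity of a stabilised ylide. Reduction with i-Bu2AlH (CH2Cl2, −78 °C) gives 8.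

3. Step 11. Hydride may be delivered to the more substituted terminus of the π-allyl intermediate, or the intermediate may equilibrate between syn and anti forms, so that the C7'=C8' alkene is transposed or loses its E geometry. The fallback forms C5'–C6' without a sulfonyl group, by α,α'-selective allyl–allyl coupling of an allylbarium reagent; it sets out from 9 and comes back at 16. Geranyl chloride is oxidised (SeO2 cat., t-BuOOH, CH2Cl2) to (2E,6E)-8-chloro-2,6-dimethylocta-2,6-dien-1-ol F6 and silylated (TBSCl, imidazole) to tert-butyl{[(2E,6E)-8-chloro-2,6-dimethylocta-2,6-dien-1-yl]oxy}dimethylsilane F7. Activated barium (from BaI2 and lithium biphenylide, THF, −78 °C) converts F7 into the allylbarium chloride F8. Addition of 9 at −78 °C should couple the two allyl units at their α carbons with retention of both alkene geometries and give 16 directly.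

**Further compounds**
F1 | step 4 | 3-bromo-4-chloro-5-methylphenol | Cc1cc(O)cc(Br)c1Cl
F2 | step 4 | 1-bromo-2-chloro-5-(methoxymethoxy)-3-methylbenzene | COCOc1cc(C)c(Cl)c(Br)c1
F3 | step 4 | (R)-1-[2-chloro-5-(methoxymethoxy)-3-methylphenyl]-3,7-dimethyloct-6-en-3-ol | CC(C)=CCC[C@@](C)(O)CCc1cc(OCOC)cc(C)c1Cl
F4 | step 5 | 3-[(S)-6-(methoxymethoxy)-2,8-dimethylchroman-2-yl]propanal | O=CCC[C@]1(C)CCc2cc(OCOC)cc(C)c2O1
F5 | step 5 | ethyl (E)-5-[(R)-6-(methoxymethoxy)-2,8-dimethylchroman-2-yl]-2-methylpent-2-enoate | CCOC(=O)/C(C)=C/CC[C@]1(C)CCc2cc(OCOC)cc(C)c2O1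
F6 | step 11 | (2E,6E)-8-chloro-2,6-dimethylocta-2,6-dien-1-ol | OC/C(C)=C/CC/C(C)=C/CCl
F7 | step 11 | tert-butyl{[(2E,6E)-8-chloro-2,6-dimethylocta-2,6-dien-1-yl]oxy}dimethylsilane | CC(C)(C)[Si](C)(C)OC/C(C)=C/CC/C(C)=C/CCl
F8 | step 11 | [(2E,6E)-8-(tert-butyldimethylsilyloxy)-3,7-dimethylocta-2,6-dien-1-yl]barium chloride | CC(C)(C)[Si](C)(C)OC/C(C)=C/CC/C(C)=C/C[Ba]Cl
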